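**Strategy.** Each γ-butyrolactone (O1, C2=O, C3, C4, C5) is cut at C4–C5, the bond between the ring methine that carries the veratryl CH2 group and the OCH2 carbon. The key step makes an (acyloxy)methyl radical at C5 from an iodomethyl ester and adds it 5-exo-trig to C4 of an (E)-styryl group: this closes the lactone, converts the styrene into the veratryl CH2 and sets C4 trans to the C3 stereocentre. It exploits the O1–C5H2–C4 unit of the lactone ring and the C4–CH2–aryl side chain, which can be carried as a styrene acceptor. The precursor is an open-chain bis(iodomethyl) ester of a diaryl-ether-linked bis(α-arylmethyl β,γ-unsaturated acid) from a twofold Evans alkylation; both lactones close in one operation.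

Key step: step 10

Assumption (chemistry): in the twofold steps 3, 4, 7, 8, 9 and 10 the two arms of the diaryl ether react independently under the same conditions, so each is written as one transformation and the short-lived half-converted species are not listed separately.

Step 1
Reactants: 1 3,4-dihydroxy-5-methoxybenzaldehyde; 2 benzyl bromide
Product: 3 4-(benzyloxy)-3-hydroxy-5-methoxybenzaldehyde
Conditions: BnBr (1.0 equiv), NaHCO3, NaI (cat.), DMF, 40 °C
Reagents that add atoms: none
Why: Williamson O-alkylation in which the 4-OH, para to the formyl group and therefore the more acidic phenol, is ionised selectively by the weak base, so the benzyl group should go on O-4.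

Step 2
Reactants: 3 4-(benzyloxy)-3-hydroxy-5-methoxybenzaldehyde; 4 4-fluoro-3-methoxybenzaldehyde
Product: 5 4-(benzyloxy)-3-(4-formyl-2-methoxyphenoxy)-5-methoxybenzaldehyde
Conditions: K2CO3, DMF, 120 °C
Reagents that add atoms: none
Why: Nucleophilic aromatic substitution (SNAr) in which the para-formyl group activates the C–F bond of 4 toward the phenoxide of 3 through a Meisenheimer intermediate.

Step 3
Reactants: 5 4-(benzyloxy)-3-(4-formyl-2-methoxyphenoxy)-5-methoxybenzaldehyde
Product: 6 diaryl ether bis(benzylic alcohol)
Conditions: NaBH4, MeOH/THF, 0 °C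
Reagents that add atoms: none
Why: Borohydride reduction of both aryl aldehydes to benzylic alcohols, which leaves the ether groups untouched.

Step 4
Reactants: 6 diaryl ether bis(benzylic alcohol)
Product: 7 diaryl ether bis(benzylic bromide)
Conditions: PBr3, CH2Cl2, 0 °C; used at once
Reagents that add atoms: phosphorus tribromide, BrP(Br)Br
Why: Conversion of both electron-rich benzylic alcohols into bromides through phosphite esters that are displaced by bromide (SN2).

Step 5
Reactants: 8 3,4-dimethoxybenzaldehyde; 9 (2-carboxyethyl)triphenylphosphonium bromide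
Product: 11 (E)-4-(3,4-dimethoxyphenyl)but-3-enoic acid, via ylide carboxylate 10 (not isolated)
Conditions: NaHMDS (2.1 equiv), THF, 0 °C; then 8, 0 °C → rt; aq. HCl
Reagents that add atoms: NaHMDS, [Na+].C[Si](C)(C)[N-][Si](C)(C)C (sodium only in intermediate 10; nothing remains in 11)
Why: Wittig olefination with the carboxylate-bearing ylide, which should give the β,γ-unsaturated acid mainly as the E isomer, a minor Z isomer being removable by crystallisation.

Step 6
Reactants: 11 (E)-4-(3,4-dimethoxyphenyl)but-3-enoic acid; 12 (S)-4-benzyloxazolidin-2-one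
Product: 14 (S)-4-benzyl-3-[(E)-4-(3,4-dimethoxyphenyl)but-3-enoyl]oxazolidin-2-one, via mixed pivalic anhydride 13 (not isolated)
Conditions: PivCl, Et3N, THF, −20 °C; then LiCl, 12, −20 °C → rt
Reagents that add atoms: pivaloyl chloride, CC(C)(C)C(=O)Cl (pivaloyl group only in intermediate 13; nothing remains in 14)
Why: N-acylation of the oxazolidinone through the mixed anhydride under LiCl/Et3N activation, mild enough to keep the alkene in the β,γ position and without effect on the auxiliary stereocentre.

Step 7
Reactants: 14 (S)-4-benzyl-3-[(E)-4-(3,4-dimethoxyphenyl)but-3-enoyl]oxazolidin-2-one (2.4 equiv); 7 diaryl ether bis(benzylic bromide)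
Product: 16 twofold alkylated bis-imide (2S at both new α-carbons), via sodium Z-enolate 15 (not isolated)
Conditions: NaHMDS, THF, −78 °C; then 7, −78 → −40 °C
Reagents that add atoms: NaHMDS, [Na+].C[Si](C)(C)[N-][Si](C)(C)C (sodium only in intermediate 15; nothing remains in 16)
Why: Twofold Evans asymmetric alkylation in which the chelated Z-dienolate reacts at its α-carbon on the face opposite the auxiliary benzyl group, which sets the S configuration at each new stereocentre (the future C3 of each lactone).

Step 8
Reactants: 16 twofold alkylated bis-imide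
Product: 18 bis(α-arylmethyl β,γ-unsaturated acid), via bis(peroxy acid) 17 (not isolated)
Conditions: LiOH, H2O2, THF/H2O, 0 °C; then aq. Na2SO3; HCl to pH 3
Reagents that add atoms: hydrogen peroxide, OO, acting as lithium hydroperoxide, [Li+].[O-]O (both oxygens in intermediate 17; one per arm remains in 18)
Why: Hydroperoxide-mediated cleavage of the imide at the exocyclic carbonyl followed by sulfite reduction of the peracid, a weakly basic method that should leave the α-stereocentres and the β,γ-alkenes intact.

Step 9
Reactants: 18 bis(α-arylmethyl β,γ-unsaturated acid)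
Product: 20 bis(iodomethyl) ester, via bis(chloromethyl) ester 19 (not isolated)
Conditions: ClCH2OSO2Cl, NaHCO3, Bu4NHSO4 (cat.), CH2Cl2/H2O, 0 °C → rt; then NaI, acetone, rt, dark
Reagents that add atoms: chloromethyl chlorosulfate, ClCOS(=O)(=O)Cl (the CH2 unit; its chlorine only in intermediate 19); sodium iodide, [Na+].[I-]
Why: Phase-transfer O-alkylation of the carboxylates by chloromethyl chlorosulfate (chlorosulfate leaves) followed by Finkelstein exchange of chloride for iodide, all under near-neutral conditions that preserve the α-stereocentres.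

Step 10
Reactants: 20 bis(iodomethyl) ester
Product: 21 O-benzyl bis-lactone (3S,4S in both lactones)
Conditions: Bu3SnH (slow addition), AIBN (cat.), PhH (0.003 M), 80 °C
Reagents that add atoms: none
Why: Tributyltin radical abstracts iodine from each O–CH2–I group to give an (acyloxy)methyl radical at the future lactone carbon C5, which adds to C4, the styrene carbon remote from the aryl group, and the resulting benzylic radical at the future veratryl CH2 takes hydrogen from Bu3SnH. The closest known reaction type is the tin-hydride-mediated cyclisation of (alk-3-enoyloxy)methyl radicals, generated from iodomethyl alk-3-enoates, to γ-butyrolactones. Each lactone ring closes in the 5-exo-trig mode; 6-endo attack at the aryl-bearing carbon is disfavoured because it would forgo the benzylic radical. The new stereocentre at C4 is controlled by the existing C3 stereocentre: in the chair-like 5-exo transition state the C3 arylmethyl group sits pseudo-equatorial, so the radical adds to the alkene face anti to it and the trans (3S,4S) lactone should predominate. The step needs cyclisation to outrun direct reduction of the radical, since the ester must first rotate into its s-cis conformer; the activated styrene acceptor, high dilution and slow stannane addition secure this, and the neutral conditions leave the epimerisable C3 centre untouched.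

Step 11
Reactants: 21 O-benzyl bis-lactone
Product: 22 CNP0183104.1
Conditions: H2 (1 atm), Pd/C (palladium on carbon), EtOAc/MeOH, rt
Reagents that add atoms: none
Why: Hydrogenolysis of the benzyl aryl ether frees the phenol, while the lactones, the diaryl ether and the methyl ethers are inert and no stereocentre is affected.

**Compound list**

1 | 3,4-dihydroxy-5-methoxybenzaldehyde (5-hydroxyvanillin) | COc1cc(C=O)cc(O)c1O | starting material
2 | benzyl bromide | BrCc1ccccc1 | starting material
3 | 4-(benzyloxy)-3-hydroxy-5-methoxybenzaldehyde | COc1cc(C=O)cc(O)c1OCc1ccccc1 | intermediate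
4 | 4-fluoro-3-methoxybenzaldehyde | COc1cc(C=O)ccc1F | starting material
5 | 4-(benzyloxy)-3-(4-formyl-2-methoxyphenoxy)-5-methoxybenzaldehyde | COc1cc(C=O)ccc1Oc1cc(C=O)cc(OC)c1OCc1ccccc1 | intermediate
6 | [4-(benzyloxy)-3-[4-(hydroxymethyl)-2-methoxyphenoxy]-5-methoxyphenyl]methanol | COc1cc(CO)ccc1Oc1cc(CO)cc(OC)c1OCc1ccccc1 | intermediate
7 | 2-(benzyloxy)-5-(bromomethyl)-1-[4-(bromomethyl)-2-methoxyphenoxy]-3-methoxybenzene | COc1cc(CBr)ccc1Oc1cc(CBr)cc(OC)c1OCc1ccccc1 | intermediate
8 | 3,4-dimethoxybenzaldehyde (veratraldehyde) | COc1ccc(C=O)cc1OC | starting material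
9 | (2-carboxyethyl)triphenylphosphonium bromide | OC(=O)CC[P+](c1ccccc1)(c1ccccc1)c1ccccc1.[Br-] | starting material
10 | sodium 3-(triphenyl-λ5-phosphanylidene)propanoate (ylide carboxylate) | [Na+].[O-]C(=O)CC=P(c1ccccc1)(c1ccccc1)c1ccccc1 | intermediate
11 | (E)-4-(3,4-dimethoxyphenyl)but-3-enoic acid | COc1ccc(/C=C/CC(=O)O)cc1OC | intermediate
12 | (S)-4-benzyloxazolidin-2-one | O=C1N[C@@H](Cc2ccccc2)CO1 | starting material
13 | (E)-4-(3,4-dimethoxyphenyl)but-3-enoic pivalic anhydride | COc1ccc(/C=C/CC(=O)OC(=O)C(C)(C)C)cc1OC | intermediate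
14 | (S)-4-benzyl-3-[(E)-4-(3,4-dimethoxyphenyl)but-3-enoyl]oxazolidin-2-one | COc1ccc(/C=C/CC(=O)N2[C@@H](Cc3ccccc3)COC2=O)cc1OC | intermediate
15 | sodium (Z)-enolate of 14 (O–Na and the styryl group cis on the enolate double bond) | COc1ccc(/C=C/C=C(\[O-])N2[C@@H](Cc3ccccc3)COC2=O)cc1OC.[Na+] | intermediate
16 | bis-imide: the diaryl ether core of 7 in which each former CH2Br carbon is bonded to C2 of a (2S,3E)-4-(3,4-dimethoxyphenyl)-1-[(S)-4-benzyl-2-oxooxazolidin-3-yl]-1-oxobut-3-en-2-yl unit | O=C(N1[C@@H](Cc2ccccc2)COC1=O)[C@H](/C=C/c1ccc(OC)c(OC)c1)Cc1ccc(Oc2cc(C[C@@H](/C=C/c3ccc(OC)c(OC)c3)C(=O)N3[C@@H](Cc4ccccc4)COC3=O)cc(OC)c2OCc2ccccc2)c(OC)c1 | intermediate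
17 | bis(peroxy acid): as 18 with both CO2H groups as CO3H, (2S,3E) in both arms | OOC(=O)[C@H](/C=C/c1ccc(OC)c(OC)c1)Cc1ccc(Oc2cc(C[C@@H](/C=C/c3ccc(OC)c(OC)c3)C(=O)OO)cc(OC)c2OCc2ccccc2)c(OC)c1 | intermediate
18 | diacid: the diaryl ether core of 7 in which each former CH2Br carbon is bonded to C2 of a (2S,3E)-4-(3,4-dimethoxyphenyl)but-3-enoic acid | OC(=O)[C@H](/C=C/c1ccc(OC)c(OC)c1)Cc1ccc(Oc2cc(C[C@@H](/C=C/c3ccc(OC)c(OC)c3)C(=O)O)cc(OC)c2OCc2ccccc2)c(OC)c1 | intermediate
19 | bis(chloromethyl) ester of 18, (2S,3E) in both arms | ClCOC(=O)[C@H](/C=C/c1ccc(OC)c(OC)c1)Cc1ccc(Oc2cc(C[C@@H](/C=C/c3ccc(OC)c(OC)c3)C(=O)OCCl)cc(OC)c2OCc2ccccc2)c(OC)c1 | intermediate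
20 | bis(iodomethyl) ester of 18, (2S,3E) in both arms | ICOC(=O)[C@H](/C=C/c1ccc(OC)c(OC)c1)Cc1ccc(Oc2cc(C[C@@H](/C=C/c3ccc(OC)c(OC)c3)C(=O)OCI)cc(OC)c2OCc2ccccc2)c(OC)c1 | intermediate
21 | O-benzyl ether of the target: both lactones (3S,4S), trans | COc1ccc(C[C@@H]2COC(=O)[C@H]2Cc2ccc(Oc3cc(C[C@@H]4C(=O)OC[C@H]4Cc4ccc(OC)c(OC)c4)cc(OC)c3OCc3ccccc3)c(OC)c2)cc1OC | intermediate
22 | CNP0183104.1: (3S,4S)-4-(3,4-dimethoxybenzyl)-3-[[4-[5-[[(3S,4S)-4-(3,4-dimethoxybenzyl)-2-oxooxolan-3-yl]methyl]-2-hydroxy-3-methoxyphenoxy]-3-methoxyphenyl]methyl]oxolan-2-one | COc1ccc(C[C@@H]2COC(=O)[C@H]2Cc2ccc(Oc3cc(C[C@@H]4C(=O)OC[C@H]4Cc4ccc(OC)c(OC)c4)cc(OC)c3O)c(OC)c2)cc1OC | target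

**Step count.** Total: 11 steps. Longest linear sequence: 9 steps (steps 1, 2, 3, 4, 7, 8, 9, 10, 11, from 5-hydroxyvanillin); the second branch (steps 5 and 6) joins at step 7.

**Steps most likely to fail**

1. Step 10 (key step).
   - What may go wrong: the (acyloxy)methyl radical may be reduced before it cyclises, because the ester has to rotate out of its preferred s-trans conformation first. Addition to the wrong alkene face would give a cis lactone that cannot be corrected by base, since epimerisation at C3 would lead into the enantiomeric trans series. As the step is twofold, each shortfall counts twice.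
   - Fallback: it sets out from dibromide 7 and comes back to the route at compound 21. Commercial 3-(3,4-dimethoxyphenyl)propan-1-ol would be acylated with bromoacetyl bromide (NaHCO3, MeCN, 0 °C) to 3-(3,4-dimethoxyphenyl)propyl bromoacetate F1. With N,N'-ditosylhydrazine and DBU (THF, 0 °C) this should give 3-(3,4-dimethoxyphenyl)propyl diazoacetate F2. Enantioselective intramolecular C–H insertion of the derived rhodium carbene would follow (CH2Cl2, reflux), using the chiral dirhodium carboxamidate Rh2(MPPIM)4 (MPPIM = methyl 1-(3-phenylpropanoyl)-2-oxoimidazolidine-4-carboxylate) in the enantiomeric form that leads to the S lactone. It should give (S)-4-(3,4-dimethoxybenzyl)dihydrofuran-2(3H)-one F3. Its lithium enolate (LiHMDS, THF, −78 °C, 2.3 equiv) would then be alkylated twice by dibromide 7 (DMPU, −78 → −30 °C), each time anti to the C4 substituent. This should give the trans,trans compound 21 directly, and the route continues with step 11.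

2. Step 8.
   - What may go wrong: hydroperoxide may attack the ring carbonyl of the auxiliary, the intermediate peracid may oxidise the electron-rich styrenes, or configuration may be lost at the doubly activated α-carbon.
   - Fallback: it sets out from bis-imide 16 and comes back at diacid 18. Transesterification with bromomagnesium allyloxide (allyl alcohol, MeMgBr, THF, 0 °C), in which magnesium chelation directs attack to the exocyclic carbonyl, should give the bis(allyl ester) F4. The allyl groups would then be removed under neutral, non-oxidising conditions with Pd(PPh3)4 (zerovalent palladium) and morpholine (THF, rt) to return 18.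

3. Step 9.
   - What may go wrong: the iodomethyl groups may be lost during halide exchange and work-up, by hydrolysis or by attack of residual carboxylate (methylene diester formation), on a compound that tolerates neither light nor prolonged chromatography.
   - Fallback: it sets out from diacid 18 and comes back at compound 21. O-alkylation of the dicaesium salt with chloromethyl phenyl selenide (Cs2CO3, DMF, rt) should give the bis[(phenylselanyl)methyl] ester F5, an O,Se-acetal that can be purified and stored. Under the conditions of step 10 (Bu3SnH, AIBN, PhH, 80 °C, slow addition) the tin radical would abstract the phenylselanyl group and generate the same (acyloxy)methyl radicals, which should cyclise to 21.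

**Further compounds**

F1 | step 10 | 3-(3,4-dimethoxyphenyl)propyl bromoacetate | COc1ccc(CCCOC(=O)CBr)cc1OC
F2 | step 10 | 3-(3,4-dimethoxyphenyl)propyl diazoacetate | COc1ccc(CCCOC(=O)C=[N+]=[N-])cc1OC
F3 | step 10 | (S)-4-(3,4-dimethoxybenzyl)dihydrofuran-2(3H)-one | COc1ccc(C[C@@H]2COC(=O)C2)cc1OC
F4 | step 8 | bis(allyl ester) of diacid 18, (2S,3E) in both arms | C=CCOC(=O)[C@H](/C=C/c1ccc(OC)c(OC)c1)Cc1ccc(Oc2cc(C[C@@H](/C=C/c3ccc(OC)c(OC)c3)C(=O)OCC=C)cc(OC)c2OCc2ccccc2)c(OC)c1
F5 | step 9 | bis[(phenylselanyl)methyl] ester of diacid 18, (2S,3E) in both arms | c1ccccc1[Se]COC(=O)[C@H](/C=C/c1ccc(OC)c(OC)c1)Cc1ccc(Oc2cc(C[C@@H](/C=C/c3ccc(OC)c(OC)c3)C(=O)OC[Se]c3ccccc3)cc(OC)c2OCc2ccccc2)c(OC)c1
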